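**Retrosynthetic overview**
1. Target 17 ⇐ Luche reduction of 9-ketone 16 ⇐ anisoylation of 6α-hydroxy enone 14 ⇐ two α-face oxygenations (Schenck ene/dehydration, then vinylogous Rubottom) of dauc-8-en-4β-ol 10, the presumed first cyclase product.
2. 10 ⇐ one cation–olefin cascade on the acyclic farnesane keto-allylsilane 8. C4–C5 (five-membered ring) closes first, then C1–C10 (seven-membered ring). These are the same two bonds, formed across the same E-alkene, as in the nerolidyl → daucyl cyclisation. C4=O stands in for the water-quenched C4 cation and PhMe2Si on C8 for the diphosphate.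
3. 8 ⇐ enolate allylation of 3-methylbutan-2-one with bromide 5 ⇐ Riley oxidation of (R)-linalylsilane 3 ⇐ enantioselective SN2′ silylation of geranyl phosphate 2 ⇐ geraniol.

Assumption: daucane numbering is used for chain and ring carbons throughout (C1 quaternary, C4 carbinol, C5 ring-fusion CH, C6 ester carbon, C8 methyl-bearing alkene carbon, C9 carbinol, C10 CH2, C14/C15 methyls), and the carbene-ligand enantiomer in step 2 is the one that gives the (R)-silane.

**Step 1**
Reactants: 1 geraniol [(2E)-3,7-dimethylocta-2,6-dien-1-ol]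
Product: 2 geranyl diethyl phosphate [(2E)-3,7-dimethylocta-2,6-dien-1-yl diethyl phosphate]
Conditions: ClP(O)(OEt)2, pyridine, CH2Cl2, 0 °C to rt
Reagents that add atoms: diethyl chlorophosphate, CCOP(=O)(Cl)OCC
Why: O-phosphorylation (substitution at phosphorus) installs the leaving group needed for copper-catalysed SN2′ chemistry, leaves the E-alkene untouched and creates no stereocentre.

**Step 2**
Reactants: 2 geranyl diethyl phosphate
Product: 3 (R)-linalylsilane {[(3R)-3,7-dimethylocta-1,6-dien-3-yl](dimethyl)phenylsilane}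
Conditions: PhMe2Si–Bpin, CuCl (5 mol %), chiral hydroxy-armed imidazolinium salt (carbene precursor, 5.5 mol %), NaOH, THF, 0 °C to rt
Reagents that add atoms: (dimethylphenylsilyl)boronic acid pinacol ester, C[Si](C)(c1ccccc1)B1OC(C)(C)C(C)(C)O1
Why: Copper-catalysed enantioselective γ-selective allylic substitution (SN2′) with a silyl–boron pronucleophile is a known route from γ,γ-disubstituted E-allyl phosphates to α-tetrasubstituted allylsilanes, and the chiral carbene–copper silyl species adds to one face of C8 anti to the phosphate, which sets the (R) Si-bearing centre.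

**Step 3**
Reactants: 3 (R)-linalylsilane
Product: 4 (2E,6R)-6-[dimethyl(phenyl)silyl]-2,6-dimethylocta-2,7-dien-1-ol
Conditions: SeO2 (0.2 equiv), t-BuOOH, salicylic acid (cat.), CH2Cl2, 0 °C to rt
Reagents that add atoms: tert-butyl hydroperoxide, CC(C)(C)OO
Why: Riley allylic oxidation (ene reaction then [2,3]-shift) hydroxylates the E-methyl group of the isopropylidene end with its usual E-selectivity, and the vinyl group is inert because C8 carries no allylic hydrogen, so the C8 centre is untouched.

**Step 4**
Reactants: 4 allylic alcohol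
Product: 5 [(3R,6E)-8-bromo-3,7-dimethylocta-1,6-dien-3-yl](dimethyl)phenylsilane
Conditions: CBr4, PPh3, CH2Cl2, 0 °C
Reagents that add atoms: carbon tetrabromide, BrC(Br)(Br)Br
Why: The Appel reaction replaces the primary allylic OH by Br through SN2 under neutral conditions, so neither the E-geometry nor the acid-sensitive allylsilane is disturbed.

**Step 5**
Reactants: 5 allylic bromide; 6 3-methylbutan-2-one
Product: 8 (6E,10R)-10-[dimethyl(phenyl)silyl]-2,6,10-trimethyldodeca-6,11-dien-3-one, via kinetic lithium enolate 7 (not isolated)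
Conditions: LDA, 6, THF, −78 °C; then 5, DMPU, −78 to −20 °C
Reagents that add atoms: 3-methylbutan-2-one (6), CC(=O)C(C)C
Why: Kinetic enolate alkylation, in which LDA deprotonates the methyl side of the ketone and the enolate displaces the primary allylic bromide by SN2, completes the C15 farnesane chain without forming a new stereocentre.

**Step 6 (key step)**
Reactants: 8 keto-allylsilane
Product: 10 dauc-8-en-4β-ol (trans-fused; 15-CH3 β; H-5 α; 4-OH β; 1R,4R,5R), via cyclopentyl cation aluminate 9 (not isolated)
Conditions: MeAlCl2 (2 equiv), CH2Cl2 (0.005 M), −78 to −40 °C; aq. Rochelle salt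
Reagents that add atoms: none
Why: Proposed new method: MeAlCl2 binds the isopropyl ketone and the E-trisubstituted alkene attacks it through C5 (Prins closure of a γ,δ-unsaturated ketone, a known reversible MeAlCl2-initiated event) to give tertiary cation 9, which the tertiary allylsilane traps at C1 through C10 in an anti-SE2′ Hosomi–Sakurai-type termination (closest known type: allylsilane-terminated cation–olefin cyclisation), so that anti addition across the E-alkene gives the trans fusion, the isopropyl group takes the side away from C6 (4β-O), and the (R)-silane, which reaches a chair-like anti-SE2′ geometry with a cis ring alkene on only one face of C1, selects the natural enantiomeric series because the first closure is reversible.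

**Step 7**
Reactants: 10 dauc-8-en-4β-ol
Product: 12 4β-hydroxydauc-7-en-9-one, via 9α-hydroperoxide 11 (not isolated)
Conditions: O2, tetraphenylporphyrin (1 mol %), visible light, Ac2O, pyridine, CH2Cl2, 0 °C to rt
Reagents that add atoms: oxygen, O=O
Why: A Schenck ene reaction of singlet oxygen takes a ring hydrogen from C7 on the more substituted side of the alkene and places OOH on C9 with a shift to Δ7, a Kornblum–DeLaMare-type dehydration of the acetylated hydroperoxide then gives the enone, and the transient C9 centre is erased so the face of attack does not matter.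

**Step 8**
Reactants: 12 4β-hydroxydauc-7-en-9-one
Product: 14 4β,6α-dihydroxydauc-7-en-9-one, via bis-silyl dienol ether 13 (not isolated)
Conditions: TMSOTf (2.5 equiv), Et3N, CH2Cl2, 0 °C; mCPBA, NaHCO3, −20 °C; aq. citric acid, THF
Reagents that add atoms: 3-chloroperbenzoic acid, OOC(=O)c1cccc(Cl)c1; trimethylsilyl triflate, C[Si](C)(C)OS(=O)(=O)C(F)(F)F (silyl groups only in 13)
Why: In this vinylogous Rubottom oxidation, soft enolisation gives the linear 6,8-dienol silyl ether, the peracid attacks the unhindered γ,δ-alkene rather than the fully substituted C8, and it comes from the α-face because the axial 15-methyl on the C1 flap covers the β-face, which sets 6α-OH.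

**Step 9**
Reactants: 14 4β,6α-dihydroxydauc-7-en-9-one; 15 4-methoxybenzoyl chloride
Product: 16 6α-(4-methoxybenzoyloxy)-4β-hydroxydauc-7-en-9-one
Conditions: 15, Et3N, DMAP (cat.), CH2Cl2, 0 °C to rt
Reagents that add atoms: 4-methoxybenzoyl chloride (15), COc1ccc(cc1)C(Cl)=O
Why: DMAP-catalysed O-acylation esterifies only the secondary allylic 6-OH, the tertiary 4-OH being inert, with retention at C6.

**Step 10**
Reactants: 16 enone anisate
Product: 17 target, 6α-(4-methoxybenzoyloxy)dauc-7-ene-4β,9β-diol (1R,4R,5S,6S,9R)
Conditions: NaBH4, CeCl3·7H2O, MeOH, −78 °C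
Reagents that add atoms: none
Why: Luche reduction gives clean 1,2-reduction of the enone without touching the ester, and hydride arrives from the open α-face, anti to the 15-methyl group, which sets 9β-OH (9R).

**Compound list**
1 | geraniol | CC(C)=CCC/C(C)=C/CO | starting material
2 | geranyl diethyl phosphate | CC(C)=CCC/C(C)=C/COP(=O)(OCC)OCC | intermediate
3 | [(3R)-3,7-dimethylocta-1,6-dien-3-yl](dimethyl)phenylsilane | C=C[C@@](C)(CCC=C(C)C)[Si](C)(C)c1ccccc1 | intermediate
4 | (2E,6R)-6-[dimethyl(phenyl)silyl]-2,6-dimethylocta-2,7-dien-1-ol | C=C[C@@](C)(CC/C=C(\C)CO)[Si](C)(C)c1ccccc1 | intermediate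
5 | [(3R,6E)-8-bromo-3,7-dimethylocta-1,6-dien-3-yl](dimethyl)phenylsilane | C=C[C@@](C)(CC/C=C(\C)CBr)[Si](C)(C)c1ccccc1 | intermediate
6 | 3-methylbutan-2-one | CC(=O)C(C)C | starting material
7 | lithium 3-methylbut-1-en-2-olate | [Li+].[O-]C(=C)C(C)C | intermediate
8 | (6E,10R)-10-[dimethyl(phenyl)silyl]-2,6,10-trimethyldodeca-6,11-dien-3-one | C=C[C@@](C)(CC/C=C(\C)CCC(=O)C(C)C)[Si](C)(C)c1ccccc1 | intermediate
9 | cyclopentyl cation aluminate zwitterion (C4–C5 closed, cation at C1) | C[C+]1CC[C@@](O[Al-](C)(Cl)Cl)(C(C)C)[C@@H]1CC[C@](C)(C=C)[Si](C)(C)c1ccccc1 | intermediate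
10 | dauc-8-en-4β-ol | C1CC(C)=CC[C@@]2(C)CC[C@@](O)(C(C)C)[C@H]12 | intermediate
11 | 9α-hydroperoxydauc-7-en-4β-ol | C1C=C(C)[C@@H](OO)C[C@@]2(C)CC[C@@](O)(C(C)C)[C@H]12 | intermediate
12 | 4β-hydroxydauc-7-en-9-one | C1C=C(C)C(=O)C[C@@]2(C)CC[C@@](O)(C(C)C)[C@H]12 | intermediate
13 | 4β,9-bis(trimethylsilyloxy)dauca-6,8-diene | C1=CC(C)=C(O[Si](C)(C)C)C[C@@]2(C)CC[C@@](O[Si](C)(C)C)(C(C)C)[C@H]12 | intermediate
14 | 4β,6α-dihydroxydauc-7-en-9-one | O[C@H]1C=C(C)C(=O)C[C@@]2(C)CC[C@@](O)(C(C)C)[C@H]12 | intermediate
15 | 4-methoxybenzoyl chloride | COc1ccc(cc1)C(Cl)=O | starting material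
16 | 6α-(4-methoxybenzoyloxy)-4β-hydroxydauc-7-en-9-one | COc1ccc(cc1)C(=O)O[C@H]1C=C(C)C(=O)C[C@@]2(C)CC[C@@](O)(C(C)C)[C@H]12 | intermediate
17 | 6α-(4-methoxybenzoyloxy)dauc-7-ene-4β,9β-diol | COc1ccc(C(=O)O[C@H]2C=C(C)[C@H](O)C[C@@]3(C)CC[C@@](O)(C(C)C)[C@H]23)cc1 | target

**Total steps:** 10. **Longest linear sequence:** 10 (1 → 17).

**Steps most likely to fail**

Step 6. The cascade may lose out to 1,2-hydride/pinacol shifts of cation 9, to protodesilylation, or to a boat-like closure that erodes the chirality relay.

Step 7. The ene reaction can also abstract H-10 or H-14, which gives a tertiary hydroperoxide or the exocyclic isomer. The fallback sets out from 10 and comes back at 12.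
- mCPBA epoxidises the alkene from the α-face to the 8α,9α-epoxide F1.
- Et2Al(tmp) isomerises it by removing H-7 to the 9α-allylic alcohol F2.
- MnO2 oxidises F2 to 12.

Step 8. The uncertainties are α′- versus γ-enolisation, attack at C8, and the facial selectivity at C6. The fallback sets out from 12 and comes back at 14.
- Rh2(caprolactamate)4 with t-BuOOH oxidises the γ-CH2 to the enedione F3.
- An Evans–Saksena reduction with Me4NBH(OAc)3, bound to the 4β-OH, delivers hydride to the β-face of the C6 ketone only. This gives 14 with 6α-OH and leaves the C9 enone untouched.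

**Further compounds**
F1 | step 7 | 8α,9α-epoxydaucan-4β-ol | C1C[C@@]3(C)O[C@H]3C[C@@]2(C)CC[C@@](O)(C(C)C)[C@H]12
F2 | step 7 | dauc-7-ene-4β,9α-diol | C1C=C(C)[C@@H](O)C[C@@]2(C)CC[C@@](O)(C(C)C)[C@H]12
F3 | step 8 | 4β-hydroxydauc-7-ene-6,9-dione | O=C1C=C(C)C(=O)C[C@@]2(C)CC[C@@](O)(C(C)C)[C@H]12
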